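A leftover opens the reckoning: at 80.0 s the flask still holds 11% of right-handed substrate, and I must say what becomes of it. Partner dissolves from the solid reagent, consumes either substrate hand, and may pass into a dormant form, while the hands may interconvert.

- gamma: left-handed substrate 0.0020 M; right-handed substrate 0.0020 M; solid reagent 4.4 mM; the very flask that is asked about, followed so far
- flask: left-handed substrate 0.0020 M; solid reagent 4.40 mM; right-handed substrate 0.0020 M; time 2.5 min

gamma run (percent of the left-handed substrate and right-handed substrate together charged)

| time / s | left-handed product / % | right-handed substrate / % |
|---|---|---|
| 10.0 | 8 | 44 |
| 15.0 | 13 | 38 |
| 25.0 | 21 | 35 |
| 50.0 | 39 | 19 |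
| 80.0 | 48 | 11 |

(readings scatter by 1.5 percentage points)

- partner is single-handed; left-handed substrate and right-handed substrate are mirror images of each other, charged as a racemate, each of them at the stated concentration
- as a solid, counted per litre of solution: solid reagent
- the numbers in the tables scatter by 1.5 percentage points (one standard deviation)
- steps under discussion: partner + right-handed substrate -> right-handed product; left-handed substrate <-> right-handed substrate; partner + left-handed substrate -> left-handed product; partner <-> dormant form; solid reagent <-> partner
- at the start none of the solid reagent is in solution
- the handed part of partner does not stay in what it makes, so the products of the two hands are mirror images too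

1. left-handed product present at 2.5 min, in percent of the left-handed substrate and right-handed substrate together charged
2. right-handed substrate present at 2.5 min, in percent of the left-handed substrate and right-handed substrate together charged
3. left-handed substrate present at 2.5 min, in percent of the left-handed substrate and right-handed substrate together charged
4. concentration of partner at 2.5 min, in M

Let S be the right-handed substrate. I guess that the hands stay equal, so what has been consumed is the charge less S counted for each hand. The left share, left-handed product per substrate consumed of either hand, is then 61.5% at 80.0 s. Next I integrate the loss of S in closed form, as an exponential. That takes partner as steady, which is a rough assumption, as the solid reagent charged stands at 1.10 times the substrate. From 50.0 s to 80.0 s the readings give a constant of 0.0182 /s, so on this assumption S at 2.5 min comes to 3.07%, and left-handed substrate the same. Left-handed product comes to 57.7%.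

The weak link is the guess of equal hands, so I test it. At 50.0 s the share reads 62.9%, about the same as at 80.0 s. Pooled, the two readings give a left share f = 62.1%, and I commit to 58.3% of left-handed product. Taking one partner per substrate, the charge leaves 0.646 mM for partner, dormant form and undissolved solid together, so I put partner below that.

The forecast says left-handed product 50%, right-handed substrate 3.5%, left-handed substrate 1.2% and partner 2.000 × 10⁻⁴ M, holding that “left-handed product approaches 50%”. On left-handed product my figure stands higher.

The flask gives left-handed product 59.6%, right-handed substrate 2.93%, left-handed substrate 2.92% and partner 4.81 × 10⁻⁴ M.

    partner + right-handed substrate → right-handed product (k = 19.2 /M/s)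
    left-handed substrate ⇌ right-handed substrate (k = 1.19 /s)
    partner + left-handed substrate → left-handed product (k = 33.3 /M/s)
    partner ⇌ dormant form (K = 0.303, k = 0.0344 /s)
    solid reagent ⇌ partner, rate k5*(cs5 - [partner]) while solid is left; crystals form when [partner] > cs5 (solubility = 1.10 mM, k = 0.211 /s)

The hands relax into each other with a half-life of 0.291 s, far shorter than the 0.44 min of left-handed substrate going to product at 0.368 min. Applied to the substrate actually consumed, f gives 58.5%.

Take the neighbour with 0.0011 M of solid reagent, the limiting reagent there. It can consume 27.5% of the substrate, so f gives 17.1% of left-handed product. That neighbour gives 17.4%, with 36.3% of right-handed substrate remaining.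

All runs stem from a simulated flask from invented constants; scatter was added.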